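**Plan**

- Retrosynthesis: the first cut is the side-chain bond C-1'–C-2' (the CH2 on C-2 of the quinolone ring to the next CH2). The second cut removes the two C–CH3 bonds at the carbinol carbon C-12', and the third the ester C–O bond of the chain precursor.
- Forward: 11-bromoundecanoic acid → methyl ester → bromo carbinol (two MeMgBr). The chain is joined in the last step to intact, commercial 2-methylquinolin-4(1H)-one, so no ring has to be built.
- Enabling feature: the CH3 on C-2 of the pyridone ring is the γ-carbon of the vinylogous amide N1–C2=C3–C4=O. Once N1–H is removed it is a 2-picolyl-type carbon on C2=N1 of the 4-oxidoquinoline, and a second deprotonation there gives a C,N-dianion that reacts at this carbon.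
- The tertiary OH needs no protecting group: it passes through the union as its lithium alkoxide, so the key step delivers the target directly.
- Stereochemistry: the target has no stereocentre and no stereogenic double bond, so nothing has to be controlled.

Key step: step 3

Remark: the target is drawn as the 4(1H)-quinolone tautomer (in equilibrium with the 4-hydroxyquinoline form); 11-bromoundecanoic acid and 2-methylquinolin-4(1H)-one are taken as commercial.

**Route**

Step 1
Reactants: 1 11-bromoundecanoic acid
Product: 2 methyl 11-bromoundecanoate
Conditions: MeOH (solvent), H2SO4 (cat.), reflux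
Reagents that add atoms: methanol, CO
Why: Fischer esterification, an acid-catalysed acyl substitution driven to the ester by methanol as solvent, in which the primary C–Br bond should survive because neutral methanol is a poor nucleophile toward a primary bromide.

Step 2
Reactants: 2 methyl 11-bromoundecanoate
Product: 5 12-bromo-2-methyldodecan-2-ol, via 12-bromododecan-2-one 3 (not isolated), via bromomagnesium 12-bromo-2-methyldodecan-2-olate 4 (not isolated)
Conditions: MeMgBr (2.5 equiv), THF, 0 °C → rt; sat. aq NH4Cl
Reagents that add atoms: methylmagnesium bromide, C[Mg]Br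
Why: Double Grignard addition to an ester: loss of methoxide gives ketone 3, which is more electrophilic than 2 and takes up the second methyl group, while a primary alkyl bromide does not couple with MeMgBr at these temperatures without a transition-metal catalyst.

Step 3
Reactants: 5 12-bromo-2-methyldodecan-2-ol; 6 2-methylquinolin-4(1H)-one
Product: 10 2-(12-hydroxy-12-methyltridecyl)quinolin-4(1H)-one, via lithium 2-(lithiomethyl)quinolin-4-olate 7 (not isolated), via lithium 12-bromo-2-methyldodecan-2-olate 8 (not isolated), via dilithium 2-(12-methyl-12-oxidotridecyl)quinolin-4-olate 9 (not isolated)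
Conditions: 6 (1.3 equiv), LDA (2.1 equiv per 6), THF, −78 → 0 °C; 5 + LDA (1.0 equiv), THF, −78 °C, added to the dianion at −78 °C, then → rt; sat. aq NH4Cl
Reagents that add atoms: none
Why: LDA removes first N1–H and then one proton of the C-2 methyl group, because the resulting carbanion is delocalised over C2=N1 and the C3–C4–O enolate system of the pyridone ring, and the C,N-dianion 7 displaces bromide from the primary carbon of 8 in an SN2 reaction. The closest known reaction type is the lateral metalation–alkylation of 2-methyl-4-quinolones and 2-methylquinolines, together with the alkylation of heterocyclic dianions at the carbanion generated last. No ring is closed and no stereocentre is formed in this step. The step needs alkylation at the exocyclic carbon and not at N1, O4 or C-3: the exocyclic carbon carries the least stabilised charge and attack there returns the aromatic lithium quinolin-4-olate, whereas attack at C-3 would leave a non-aromatic exo-methylene ring, and the lithium-bound N and O sites are poor nucleophiles toward an alkyl bromide in THF at low temperature. The tertiary hydroxyl is carried as its hindered lithium alkoxide, which can neither protonate the carbanion nor compete as a nucleophile, and the bromide is the limiting reagent so that a second alkylation finds no electrophile.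

**Compound list**

1 | 11-bromoundecanoic acid | OC(=O)CCCCCCCCCCBr | starting material
2 | methyl 11-bromoundecanoate | COC(=O)CCCCCCCCCCBr | intermediate
3 | 12-bromododecan-2-one | CC(=O)CCCCCCCCCCBr | intermediate
4 | bromomagnesium 12-bromo-2-methyldodecan-2-olate | CC(C)(O[Mg]Br)CCCCCCCCCCBr | intermediate
5 | 12-bromo-2-methyldodecan-2-ol | CC(C)(O)CCCCCCCCCCBr | intermediate
6 | 2-methylquinolin-4(1H)-one | Cc1cc(=O)c2ccccc2[nH]1 | starting material
7 | lithium 2-(lithiomethyl)quinolin-4-olate | [Li+].[Li+].[CH2-]c1cc([O-])c2ccccc2n1 | intermediate
8 | lithium 12-bromo-2-methyldodecan-2-olate | [Li+].CC(C)([O-])CCCCCCCCCCBr | intermediate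
9 | dilithium 2-(12-methyl-12-oxidotridecyl)quinolin-4-olate | [Li+].[Li+].CC(C)([O-])CCCCCCCCCCCc1cc([O-])c2ccccc2n1 | intermediate
10 | 2-(12-hydroxy-12-methyltridecyl)quinolin-4(1H)-one | CC(C)(O)CCCCCCCCCCCc1cc(=O)c2ccccc2[nH]1 | target

Total step count: 3
Longest linear sequence: 3 steps (1 → 2 → 5 → 10)

**Steps most likely to fail**

1. Step 3. The second, lateral deprotonation of the sparingly soluble lithium quinolin-4-olate may stay incomplete, and alkylation may then drift to N1 or O4 or to a second alkylation after proton transfer. The fallback sets out from 6 and 8 and comes back at 10. O-Benzylation of 6 (BnBr, K2CO3, DMF, 60 °C; the C-2 methyl group disfavours attack at N1) should give 4-(benzyloxy)-2-methylquinoline F1. Here the lateral C–H belongs to a neutral 2-methylquinoline and no N–H or O–H competes. LDA (1.1 equiv, THF, −78 °C) should give [4-(benzyloxy)quinolin-2-yl]methyllithium F2. Alkylation of this with 8 should give lithium 13-[4-(benzyloxy)quinolin-2-yl]-2-methyltridecan-2-olate F3 and, after aqueous NH4Cl, 13-[4-(benzyloxy)quinolin-2-yl]-2-methyltridecan-2-ol F4. Hydrogenolysis of the benzyl ether (H2, 1 atm, Pd/C, EtOH, rt) should then unmask the quinolone 10.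

2. Step 2. The second addition may stall through enolisation of the intermediate ketone, and the Grignard reagent may attack the primary C–Br bond (halogen–magnesium exchange, Wurtz-type coupling). The fallback sets out from 7 (made from 6 as in step 3) and comes back at 10, so that no carbinol is made next to a C–Br bond. Alkylation of 7 with commercial 11-bromoundec-1-ene (THF, −78 °C → rt) should give lithium 2-(dodec-11-en-1-yl)quinolin-4-olate F5 and, on NH4Cl work-up, 2-(dodec-11-en-1-yl)quinolin-4(1H)-one F6. Cross-metathesis with 2-methylbut-2-ene (Grubbs second-generation catalyst, CH2Cl2, 40 °C) should give 2-(12-methyltridec-11-en-1-yl)quinolin-4(1H)-one F7. Mukaiyama hydration (Mn(dpm)3 cat., PhSiH3, O2, i-PrOH, rt) should place the hydroxyl at the more substituted alkene carbon and give 10.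

3. Step 1. Methanolysis of the primary bromide on long acidic reflux, or incomplete conversion at the esterification equilibrium, may lower the purity of the ester. The fallback sets out from 1 and comes back at 5 without passing through 2. Oxalyl chloride (cat. DMF, CH2Cl2, 0 °C → rt) should give 11-bromoundecanoyl chloride F8. Direct treatment with MeMgBr (2.2 equiv, THF, −78 → 0 °C; NH4Cl work-up) should lead through 3 and 4 to 5.

**Further compounds**

F1 | step 3 | 4-(benzyloxy)-2-methylquinoline | Cc1cc(OCc2ccccc2)c2ccccc2n1
F2 | step 3 | [4-(benzyloxy)quinolin-2-yl]methyllithium | [Li+].[CH2-]c1cc(OCc2ccccc2)c2ccccc2n1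
F3 | step 3 | lithium 13-[4-(benzyloxy)quinolin-2-yl]-2-methyltridecan-2-olate | [Li+].CC(C)([O-])CCCCCCCCCCCc1cc(OCc2ccccc2)c2ccccc2n1
F4 | step 3 | 13-[4-(benzyloxy)quinolin-2-yl]-2-methyltridecan-2-ol | CC(C)(O)CCCCCCCCCCCc1cc(OCc2ccccc2)c2ccccc2n1
F5 | step 2 | lithium 2-(dodec-11-en-1-yl)quinolin-4-olate | [Li+].C=CCCCCCCCCCCc1cc([O-])c2ccccc2n1
F6 | step 2 | 2-(dodec-11-en-1-yl)quinolin-4(1H)-one | C=CCCCCCCCCCCc1cc(=O)c2ccccc2[nH]1
F7 | step 2 | 2-(12-methyltridec-11-en-1-yl)quinolin-4(1H)-one | CC(C)=CCCCCCCCCCCc1cc(=O)c2ccccc2[nH]1
F8 | step 1 | 11-bromoundecanoyl chloride | O=C(Cl)CCCCCCCCCCBr
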